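The target is disconnected at C3–C3a and N1–C2 of ring A (the NH indole), so the crowded C3–N1' link is made early by a simple N-alkylation of ring B. Ring A carries Br on C4, C5 and C6. Its benzo ring is therefore a 3,4,5-tribromoanilino unit whose two ortho carbons (future C3a and C7) are equivalent. The precursor is a hydrazide in which the 2,4,6-tribromo-3-(methylthio)indol-1-ylacetyl group sits on the terminal nitrogen of (3,4,5-tribromophenyl)hydrazine. Its Brunner rearrangement forms both bonds and the five-membered ring in one operation, giving the oxindole as a single regioisomer. Thionation and S-methylation then aromatise ring A.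

Key step: step 6

Assumption: rotation about the C3–N1' axis is probably hindered, but the target string gives no axial descriptor, so the compound is made as the racemate; the target has no stereocentre.

Step 1
Reactants: 1 3,5-dibromoaniline; 2 ethyl (methylthio)acetate
Product: 6 racemic 4,6-dibromo-3-(methylthio)indolin-2-one, via N-chloroaniline 3 (not isolated), via azasulfonium chloride 4 (not isolated), via amino ester 5 (not isolated)
Conditions: t-BuOCl, CH2Cl2, −65 °C; 2; Et3N, −65 °C → rt; 2 M HCl, rt
Reagents that add atoms: none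
Why: Gassman oxindole synthesis: the azasulfonium ylide released by Et3N undergoes a [2,3]-sigmatropic (Sommelet–Hauser-type) shift to an ortho carbon, the two ortho carbons of 1 are equivalent so only the 4,6-dibromo pattern can arise, electron-poor anilines suit the N-chloroaniline variant, and acid lactamises 5 to 6, whose racemic C3 stereocentre is lost in step 2.

Step 2
Reactants: 6 racemic 4,6-dibromo-3-(methylthio)indolin-2-one
Product: 7 2,4,6-tribromo-3-(methylthio)-1H-indole
Conditions: POBr3, imidazole, ClCH2CH2Cl, 80 °C; ice water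
Reagents that add atoms: phosphorus oxybromide, O=P(Br)(Br)Br
Why: Lactam deoxybromination (haloimidate formation, as in Vilsmeier-type activation): O-phosphorylation of the 2-hydroxyindole tautomer, bromide substitution at C2 and loss of the acidic C3–H give the aromatic 2-bromoindole, while imidazole buffers HBr so that the C3 methylthio group stays in place.

Step 3
Reactants: 7 2,4,6-tribromo-3-(methylthio)-1H-indole; 8 ethyl bromoacetate
Product: 10 2-[2,4,6-tribromo-3-(methylthio)indol-1-yl]acetic acid, via ethyl ester 9 (not isolated)
Conditions: K2CO3, DMF, rt; then LiOH, THF/H2O, rt; 1 M HCl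
Reagents that add atoms: LiOH, [Li+].[OH-]
Why: SN2 N-alkylation of an indole N–H acidified by three bromines (C3 is blocked), followed by saponification in the same flask; the aryl thioether is too weak a nucleophile to compete and the C–Br bonds are inert to carbonate and cold hydroxide.

Step 4
Reactants: 11 3,4,5-tribromoaniline
Product: 13 (3,4,5-tribromophenyl)hydrazine, via diazonium chloride 12 (not isolated)
Conditions: NaNO2, conc. HCl/AcOH, 0 °C; SnCl2·2H2O, conc. HCl, 0 °C → rt; aq. NaOH
Reagents that add atoms: NaNO2, [Na+].[O-]N=O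
Why: Diazotisation followed by SnCl2 reduction is the classical arylhydrazine synthesis; it tolerates aryl bromides, and the AcOH/conc. HCl medium keeps the weakly basic aniline in solution.

Step 5
Reactants: 10 2-[2,4,6-tribromo-3-(methylthio)indol-1-yl]acetic acid; 13 (3,4,5-tribromophenyl)hydrazine
Product: 15 N'-(3,4,5-tribromophenyl)-2-[2,4,6-tribromo-3-(methylthio)indol-1-yl]acetohydrazide, via benzotriazolyl ester 14 (not isolated)
Conditions: EDC·HCl, HOBt, DMF, 0 °C → rt
Reagents that add atoms: none
Why: Carbodiimide/HOBt amide coupling: the terminal NH2 of 13 is far more nucleophilic than the nitrogen conjugated with the tribromophenyl ring, so acylation should give only the N'-aryl hydrazide.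

Step 6
Reactants: 15 N'-(3,4,5-tribromophenyl)-2-[2,4,6-tribromo-3-(methylthio)indol-1-yl]acetohydrazide
Product: 17 racemic 4,5,6-tribromo-3-[2,4,6-tribromo-3-(methylthio)indol-1-yl]indolin-2-one, via amino amide 16 (not isolated)
Conditions: CaH2, Ph2O, 190–210 °C, Ar; cool; degassed 1 M HCl
Reagents that add atoms: none
Why: This is the Brunner oxindole synthesis, the amide-level counterpart of the Fischer indolisation: the calcium base removes the hydrazide N–H protons and, at temperature, the doubly activated C3–H (alpha to the carbonyl and to N1'), giving an ene-hydrazide anion. Its [3,3]-sigmatropic shift joins C3 to an ortho carbon of the tribromoanilino ring (C3a) as the weak N–N bond breaks, and tautomerisation restores the arene to give amino amide 16. The freed aniline nitrogen N1 then attacks the primary amide carbon C2 in a 5-exo-trig closure and ammonia escapes, which closes the five-membered lactam of ring A irreversibly. C3 becomes a stereocentre with no controlling element, so 17 is racemic, which is harmless because C3 turns planar in step 8. The only regiochemical question, which ortho carbon is attacked, disappears because the two are related by the symmetry of the 3,4,5-tribromophenyl group, and the para carbon is out of reach of a six-membered transition state. Insoluble CaH2 is chosen over organolithium or soluble amide bases because the only bases in solution are then the substrate anions, too weak to cause bromine–metal exchange, aryne formation or metalation of C5'–H between its two bromines, and 17 is shielded as its aromatic 2-oxidoindole salt until the acidic quench.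

Step 7
Reactants: 17 racemic 4,5,6-tribromo-3-[2,4,6-tribromo-3-(methylthio)indol-1-yl]indolin-2-one
Product: 18 racemic 4,5,6-tribromo-3-[2,4,6-tribromo-3-(methylthio)indol-1-yl]indoline-2-thione
Conditions: Lawesson's reagent, toluene, 90 °C, Ar
Reagents that add atoms: Lawesson's reagent, COc1ccc(cc1)P1(=S)SP(=S)(S1)c1ccc(OC)cc1
Why: Lactam thionation with Lawesson's reagent (Wittig-like thiaoxaphosphetane cycloreversion) is standard for oxindoles and touches neither the C–Br bonds nor the thioether; C3 stays racemic.

Step 8
Reactants: 18 racemic 4,5,6-tribromo-3-[2,4,6-tribromo-3-(methylthio)indol-1-yl]indoline-2-thione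
Product: 19 4,5,6-tribromo-2-(methylthio)-3-[2,4,6-tribromo-3-(methylthio)indol-1-yl]-1H-indole (target)
Conditions: MeI (1.05 equiv), K2CO3, acetone, 0 °C → rt, Ar
Reagents that add atoms: iodomethane, CI
Why: S-alkylation of a thiolactam: the soft indole-2-thiolate anion formed by K2CO3 attacks MeI at sulfur and the product settles as the aromatic 1H-indole, which erases the C3 stereocentre, while a single equivalent of MeI at low temperature spares N1–H.

Compound list
1 | 3,5-dibromoaniline | Nc1cc(Br)cc(Br)c1 | starting material
2 | ethyl (methylthio)acetate | CCOC(=O)CSC | starting material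
3 | N-chloro-3,5-dibromoaniline | ClNc1cc(Br)cc(Br)c1 | intermediate
4 | (3,5-dibromoanilino)(2-ethoxy-2-oxoethyl)(methyl)sulfonium chloride, racemic | CCOC(=O)C[S+](C)Nc1cc(Br)cc(Br)c1.[Cl-] | intermediate
5 | racemic ethyl 2-(2-amino-4,6-dibromophenyl)-2-(methylthio)acetate | CCOC(=O)C(SC)c1c(N)cc(Br)cc1Br | intermediate
6 | racemic 4,6-dibromo-3-(methylthio)indolin-2-one | CSC1C(=O)Nc2cc(Br)cc(Br)c21 | intermediate
7 | 2,4,6-tribromo-3-(methylthio)-1H-indole | CSc1c(Br)[nH]c2cc(Br)cc(Br)c12 | intermediate
8 | ethyl bromoacetate | CCOC(=O)CBr | starting material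
9 | ethyl 2-[2,4,6-tribromo-3-(methylthio)indol-1-yl]acetate | CCOC(=O)Cn1c(Br)c(SC)c2c(Br)cc(Br)cc21 | intermediate
10 | 2-[2,4,6-tribromo-3-(methylthio)indol-1-yl]acetic acid | OC(=O)Cn1c(Br)c(SC)c2c(Br)cc(Br)cc21 | intermediate
11 | 3,4,5-tribromoaniline | Nc1cc(Br)c(Br)c(Br)c1 | starting material
12 | 3,4,5-tribromobenzenediazonium chloride | N#[N+]c1cc(Br)c(Br)c(Br)c1.[Cl-] | intermediate
13 | (3,4,5-tribromophenyl)hydrazine | NNc1cc(Br)c(Br)c(Br)c1 | intermediate
14 | benzotriazol-1-yl 2-[2,4,6-tribromo-3-(methylthio)indol-1-yl]acetate | O=C(Cn1c(Br)c(SC)c2c(Br)cc(Br)cc21)On1nnc2ccccc12 | intermediate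
15 | N'-(3,4,5-tribromophenyl)-2-[2,4,6-tribromo-3-(methylthio)indol-1-yl]acetohydrazide | O=C(Cn1c(Br)c(SC)c2c(Br)cc(Br)cc21)NNc1cc(Br)c(Br)c(Br)c1 | intermediate
16 | racemic 2-(6-amino-2,3,4-tribromophenyl)-2-[2,4,6-tribromo-3-(methylthio)indol-1-yl]acetamide | NC(=O)C(c1c(N)cc(Br)c(Br)c1Br)n1c(Br)c(SC)c2c(Br)cc(Br)cc21 | intermediate
17 | racemic 4,5,6-tribromo-3-[2,4,6-tribromo-3-(methylthio)indol-1-yl]indolin-2-one | O=C1Nc2cc(Br)c(Br)c(Br)c2C1n1c(Br)c(SC)c2c(Br)cc(Br)cc21 | intermediate
18 | racemic 4,5,6-tribromo-3-[2,4,6-tribromo-3-(methylthio)indol-1-yl]indoline-2-thione | S=C1Nc2cc(Br)c(Br)c(Br)c2C1n1c(Br)c(SC)c2c(Br)cc(Br)cc21 | intermediate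
19 | 4,5,6-tribromo-2-(methylthio)-3-[2,4,6-tribromo-3-(methylthio)indol-1-yl]-1H-indole | CSc1[nH]c2cc(Br)c(Br)c(Br)c2c1-n1c(Br)c(SC)c2c(Br)cc(Br)cc21 | target

Total steps: 8. Longest linear sequence: 7 (steps 1, 2, 3, 5, 6, 7, 8; step 4 is the side branch).

Steps most likely to fail

**Step 6.** Long heating near 200 °C may let debromination, attack of a hydrazide nitrogen on the C2' bromine position, or N–N homolysis outrun enolisation and the [3,3] shift.

- The fallback moves the same C3–C3a and N1–C2 construction into the N–O series, where the anionic hetero-Claisen shift of an O-acyl-N-arylhydroxylamine enolate is known to run at low temperature.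
- It sets out from acid 10 and returns at 17.
- Purchased 1,2,3-tribromo-5-nitrobenzene is reduced with Zn and NH4Cl in aqueous THF to N-(3,4,5-tribromophenyl)hydroxylamine F1.
- Boc2O caps the nitrogen to give tert-butyl hydroxy(3,4,5-tribromophenyl)carbamate F2.
- EDC·HCl and DMAP join 10 to the oxygen of F2 to give tert-butyl {[2-(2,4,6-tribromo-3-(methylthio)indol-1-yl)acetyl]oxy}(3,4,5-tribromophenyl)carbamate F3.
- KN(SiMe3)2 in THF at −78 °C forms the ester enolate, whose [3,3] shift to either of the equivalent ortho carbons should give racemic 2-[6-(tert-butoxycarbonylamino)-2,3,4-tribromophenyl]-2-[2,4,6-tribromo-3-(methylthio)indol-1-yl]acetic acid F4.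
- TFA in CH2Cl2 removes the Boc group and the amino acid lactamises to 17.

**Step 2.** Acid-promoted loss or migration of the methylthio group, or breakdown of the sensitive N–H 2-bromoindole, may occur during the hot deoxybromination.

- The fallback brings in the C2 bromine by electrophilic substitution instead of from a lactam.
- It sets out from 1 and returns at 7.
- A Gassman indole synthesis on 1 (t-BuOCl, then (methylthio)acetaldehyde dimethyl acetal, then Et3N, CH2Cl2, −65 °C → rt) should give racemic 3,5-dibromo-2-[2,2-dimethoxy-1-(methylthio)ethyl]aniline F5.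
- Aqueous HCl unmasks the aldehyde and closes the ring to 4,6-dibromo-3-(methylthio)-1H-indole F6.
- One equivalent of NBS in dry CH2Cl2 at −78 → 0 °C brominates the only open pyrrole position, C2, to give 7.

**Step 7.** Oxygen–sulfur exchange may be slow at a lactam carbonyl crowded by the C3 substituent and the C4 bromine, and the thione may be lost by air oxidation through its thiol tautomer.

- The fallback forms the C2–S bond by electrophilic sulfenylation and avoids the thione altogether.
- It sets out from 17 and returns at 19.
- BH3·THF (0 °C → rt, acidic work-up) reduces the lactam to the 2-hydroxyindoline stage, which dehydrates to 4,5,6-tribromo-3-[2,4,6-tribromo-3-(methylthio)indol-1-yl]-1H-indole F7.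
- Methanesulfenyl chloride (from MeSSMe and SO2Cl2, CH2Cl2, −78 → 0 °C) then sulfenylates C2 of ring A. This is the known course for 3-substituted indoles and C2 is the only nucleophilic carbon left in the molecule, so the product should be 19.

Further compounds
F1 | step 6 | N-(3,4,5-tribromophenyl)hydroxylamine | ONc1cc(Br)c(Br)c(Br)c1
F2 | step 6 | tert-butyl hydroxy(3,4,5-tribromophenyl)carbamate | CC(C)(C)OC(=O)N(O)c1cc(Br)c(Br)c(Br)c1
F3 | step 6 | tert-butyl {[2-(2,4,6-tribromo-3-(methylthio)indol-1-yl)acetyl]oxy}(3,4,5-tribromophenyl)carbamate | CC(C)(C)OC(=O)N(OC(=O)Cn1c(Br)c(SC)c2c(Br)cc(Br)cc21)c1cc(Br)c(Br)c(Br)c1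
F4 | step 6 | racemic 2-[6-(tert-butoxycarbonylamino)-2,3,4-tribromophenyl]-2-[2,4,6-tribromo-3-(methylthio)indol-1-yl]acetic acid | CC(C)(C)OC(=O)Nc1cc(Br)c(Br)c(Br)c1C(C(=O)O)n1c(Br)c(SC)c2c(Br)cc(Br)cc21
F5 | step 2 | racemic 3,5-dibromo-2-[2,2-dimethoxy-1-(methylthio)ethyl]aniline | COC(OC)C(SC)c1c(N)cc(Br)cc1Br
F6 | step 2 | 4,6-dibromo-3-(methylthio)-1H-indole | CSc1c[nH]c2cc(Br)cc(Br)c12
F7 | step 7 | 4,5,6-tribromo-3-[2,4,6-tribromo-3-(methylthio)indol-1-yl]-1H-indole | Brc1cc2[nH]cc(-n3c(Br)c(SC)c4c(Br)cc(Br)cc43)c2c(Br)c1Br
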